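## Retrosynthetic overview (chroman-2-one numbering, primes for the pyranone)

1. The strategy rests on the 4-methoxy-2-pyranone ring (O1', C2'–C6') bonded through C6' to arene C6. C6' is read as a CO carbon, O1' as the oxygen of the resulting aryl ketone, and C2'–C5' (OMe on C4') as the four ring carbons of a 3-methoxycyclobutenone. C6–C6', C5'–C6' and O1'–C2' are therefore all made in one operation from an arylstannane, CO and a 4-chlorocyclobutenone.
2. The C4–aryl bond is cut last, as an enantioselective Rh 1,4-addition to a flat coumarin. This avoids an arylmetal at the di-ortho-substituted C4a.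
3. The coumarin ring (O1–C2, C3=C4) goes back to a C4a-formyl/C8a-hydroxy arene plus a two-carbon ketene ylide. The formyl group is placed on the pyranone-bearing arene by electrophilic substitution.
4. Ring order: orcinol arene (bought), then pyranone (step 7), then lactone ring as coumarin (step 10), then C4 stereocentre (step 11), then debenzylation (step 12).

Key step: step 7

Assumption: rotation about the C6–C6' aryl–pyranone bond is fast at room temperature (only H-5' and O-1' flank it on the pyranone side), so C4 (R) is the only stereogenic unit to control.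

## Route

Step 1
Reactants: 1 orcinol (5-methylbenzene-1,3-diol)
Product: 2 1,3-bis(benzyloxy)-5-methylbenzene
Conditions: BnBr (2.2 equiv), K2CO3, DMF, 60 °C
Reagents that add atoms: benzyl bromide, BrCc1ccccc1
Why: Williamson ether synthesis on both phenols, giving ethers that tolerate the later lithiation, Pd/CO, Vilsmeier and Rh steps and that leave by hydrogenolysis without touching the pyranone methyl ether.

Step 2
Reactants: 2 1,3-bis(benzyloxy)-5-methylbenzene
Product: 3 1,5-bis(benzyloxy)-2-bromo-3-methylbenzene
Conditions: NBS (1.0 equiv), MeCN, 0 °C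
Reagents that add atoms: N-bromosuccinimide, O=C1CCC(=O)N1Br
Why: Electrophilic aromatic bromination goes para to one benzyloxy group and ortho to the other (next to the methyl group) rather than to the doubly flanked site between the two ethers, and the two reactive positions are equivalent by symmetry.

Step 3
Reactants: 3 1,5-bis(benzyloxy)-2-bromo-3-methylbenzene
Product: 5 tributyl[2,4-bis(benzyloxy)-6-methylphenyl]stannane, via aryllithium 4 (not isolated)
Conditions: n-BuLi (1.05 equiv), THF, −78 °C; then Bu3SnCl, −78 °C → rt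
Reagents that add atoms: tributyltin chloride, CCCC[Sn](Cl)(CCCC)CCCC
Why: Bromine–lithium exchange at −78 °C is faster than benzylic deprotonation, and stannylation of the aryllithium fixes tin on the carbon between OBn and CH3.

Step 4
Reactants: 6 dimethyl squarate (3,4-dimethoxycyclobut-3-ene-1,2-dione)
Product: 8 3-methoxycyclobut-3-ene-1,2-dione (methyl semisquarate), via hydroxycyclobutenone 7 (not isolated)
Conditions: LiAlH(Ot-Bu)3 (1.0 equiv), THF, −78 °C, then H2O; crude in CH2Cl2, conc. aq HCl (cat.), rt
Reagents that add atoms: water, O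
Why: Bulky-hydride 1,2-reduction of one squarate carbonyl is followed by acid-catalysed allylic transposition, in which the hydroxyl leaves, water returns at the methoxy-stabilised far end of the cyclobutenyl cation and methanol is lost, the standard passage from squarate esters to semisquarates.

Step 5
Reactants: 8 3-methoxycyclobut-3-ene-1,2-dione
Product: 9 rac-4-hydroxy-3-methoxycyclobut-2-en-1-one
Conditions: LiAlH(Ot-Bu)3 (1.0 equiv), THF, −78 °C; then H2O
Reagents that add atoms: none
Why: In this 1,2-reduction of a cyclobutenedione the hydride takes the carbonyl bonded to C–OMe, because the other carbonyl is a vinylogous ester (MeO–C=C–C=O) and far less electrophilic, and the new carbinol centre is racemic and is erased in step 7.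

Step 6
Reactants: 9 rac-4-hydroxy-3-methoxycyclobut-2-en-1-one
Product: 10 rac-4-chloro-3-methoxycyclobut-2-en-1-one
Conditions: PPh3 (1.1 equiv), CCl4, CH2Cl2, 0 °C → rt
Reagents that add atoms: carbon tetrachloride, ClC(Cl)(Cl)Cl
Why: The Appel reaction runs under neutral conditions that spare the acid-labile enol ether, and direct (SN2) and allylic (SN2') entry of chloride give the same constitution because C2 and C4 exchange roles on allylic shift.

Step 7
Reactants: 5 tributyl[2,4-bis(benzyloxy)-6-methylphenyl]stannane, 10 rac-4-chloro-3-methoxycyclobut-2-en-1-one, 11 carbon monoxide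
Product: 14 6-[2,4-bis(benzyloxy)-6-methylphenyl]-4-methoxy-2H-pyran-2-one, via 4-aroylcyclobutenone 12 (not isolated), via acyl vinylketene 13 (not isolated)
Conditions: Pd2(dba)3 (2.5 mol %), P(2-furyl)3 (10 mol %), CO (3 atm), 1,4-dioxane, 50 °C; then 100 °C
Reagents that add atoms: none
Why: Pd(0) adds oxidatively to the allylic C4–Cl bond of 10 to give an η3-oxocyclobutenyl complex, CO inserts to an acylpalladium, the aryl group of 5 moves from tin to palladium and reductive elimination forms C5'–C6' and C6–C6' in 12, which is the known carbonylative Stille coupling of 4-chlorocyclobutenones with aryl- and alkenylstannanes that ends in 2-pyranones. Heating breaks the C1–C4 bond of 12 in a conrotatory 4π ring opening to 13, and the one new ring closes by an oxa-6π (pseudopericyclic) electrocyclisation in which the aroyl oxygen attacks the ketene carbon (O1'–C2'), a six-membered closure made irreversible by the aromatic character of the pyranone. No stereocentre is left, since C4 of 10 and 12 is racemic and becomes the sp2 carbon C5'. Regiochemistry is not at stake, because the allyl termini C2 and C4 of the palladium complex both carry H and are related by a mirror plane through C1 and C3, so bond formation at either end gives 12 and the methoxy group must end on C4'. Carbonylative rather than direct coupling is secured by CO pressure together with the slow transmetalation of the di-ortho-substituted stannane, which leaves time for CO insertion. The ring opening must turn the aroyl group inward, for which a ketone acceptor has only a modest bias, but the outward isomer cannot cyclise and returns to 12 by 4π closure, so the equilibrium drains through 13.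

Step 8
Reactants: 14 6-[2,4-bis(benzyloxy)-6-methylphenyl]-4-methoxy-2H-pyran-2-one
Product: 16 4,6-bis(benzyloxy)-3-(4-methoxy-2-oxo-2H-pyran-6-yl)-2-methylbenzaldehyde, via iminium chloride 15 (not isolated)
Conditions: POCl3 (2 equiv), DMF, 0 → 60 °C; then ice-water, rt
Reagents that add atoms: N,N-dimethylformamide, CN(C)C=O; water, O
Why: In this Vilsmeier–Haack formylation the weakly electrophilic chloroiminium ion attacks only the most electron-rich C–H, the arene position para to one benzyloxy group, ortho to the other and meta to the pyranone (future C4a), whereas the site between the two ethers is shielded on both sides and C3' of the pyranone is a push–pull carbon deactivated by the lactone carbonyl.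

Step 9
Reactants: 16 4,6-bis(benzyloxy)-3-(4-methoxy-2-oxo-2H-pyran-6-yl)-2-methylbenzaldehyde
Product: 17 4-(benzyloxy)-6-hydroxy-3-(4-methoxy-2-oxo-2H-pyran-6-yl)-2-methylbenzaldehyde
Conditions: MgBr2·OEt2 (1.5 equiv), toluene/Et2O, 80 °C; then H2O
Reagents that add atoms: none
Why: In this chelation-directed ether cleavage Mg(II) binds the formyl oxygen and the neighbouring benzyloxy oxygen in a six-membered chelate, so bromide removes only that benzyl group by SN2 attack, while the unchelated benzyl ether next to the pyranone and the less SN2-reactive pyranone methyl ether stay.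

Step 10
Reactants: 17 4-(benzyloxy)-6-hydroxy-3-(4-methoxy-2-oxo-2H-pyran-6-yl)-2-methylbenzaldehyde, 18 (triphenylphosphoranylidene)ketene
Product: 20 7-(benzyloxy)-6-(4-methoxy-2-oxo-2H-pyran-6-yl)-5-methyl-2H-chromen-2-one, via aryl ester ylide 19 (not isolated)
Conditions: 18 (1.2 equiv), toluene, 100 °C
Reagents that add atoms: none
Why: The phenol adds to the ketene ylide to give an ester-stabilised ylide, whose intramolecular Wittig reaction with the ortho-formyl group closes the six-membered ring, so the cis C3=C4 geometry is enforced by the tether and no alkene isomerisation is needed.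

Step 11
Reactants: 20 7-(benzyloxy)-6-(4-methoxy-2-oxo-2H-pyran-6-yl)-5-methyl-2H-chromen-2-one, 21 [4-(benzyloxy)phenyl]boronic acid
Product: 22 (4R)-7-(benzyloxy)-4-[4-(benzyloxy)phenyl]-6-(4-methoxy-2-oxo-2H-pyran-6-yl)-5-methyl-3,4-dihydro-2H-chromen-2-one
Conditions: Rh(acac)(C2H4)2 (3 mol %), (R)-SEGPHOS (3.3 mol %), 21 (excess, in portions), dioxane/H2O 10:1, 60 °C
Reagents that add atoms: none
Why: In this Hayashi–Miyaura asymmetric 1,4-addition, a reaction known for coumarins, the aryl–Rh(I)/(R)-SEGPHOS species binds the planar C3=C4 bond on the face left open by the ligand and delivers the aryl group to C4 in the sense that gives (R)-4-arylchroman-2-ones (CIP order C4a > aryl > C3 > H, unchanged here), while the in-plane C5 methyl shields neither face and the donor-substituted, trisubstituted pyranone alkenes do not insert.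

Step 12
Reactants: 22 (4R)-7-(benzyloxy)-4-[4-(benzyloxy)phenyl]-6-(4-methoxy-2-oxo-2H-pyran-6-yl)-5-methyl-3,4-dihydro-2H-chromen-2-one
Product: 23 (4R)-7-hydroxy-4-(4-hydroxyphenyl)-6-(4-methoxy-2-oxo-2H-pyran-6-yl)-5-methyl-3,4-dihydro-2H-chromen-2-one (CNP0207475.1)
Conditions: H2 (1 atm), 10 % Pd/C, EtOAc/THF, rt, stopped after uptake of 2 equiv
Reagents that add atoms: none
Why: Neutral catalytic hydrogenolysis cleaves the two aryl benzyl ethers much faster than it saturates the hindered, aromatic-like pyranone, leaves the lactone closed in an aprotic solvent and offers no pathway for epimerisation at C4.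

## Compound list

1 | orcinol (5-methylbenzene-1,3-diol) | Cc1cc(O)cc(O)c1 | starting material
2 | 1,3-bis(benzyloxy)-5-methylbenzene | Cc1cc(OCc2ccccc2)cc(OCc2ccccc2)c1 | intermediate
3 | 1,5-bis(benzyloxy)-2-bromo-3-methylbenzene | Cc1cc(OCc2ccccc2)cc(OCc2ccccc2)c1Br | intermediate
4 | [2,4-bis(benzyloxy)-6-methylphenyl]lithium | Cc1cc(OCc2ccccc2)cc(OCc2ccccc2)c1[Li] | intermediate
5 | tributyl[2,4-bis(benzyloxy)-6-methylphenyl]stannane | Cc1cc(OCc2ccccc2)cc(OCc2ccccc2)c1[Sn](CCCC)(CCCC)CCCC | intermediate
6 | dimethyl squarate (3,4-dimethoxycyclobut-3-ene-1,2-dione) | COC1=C(OC)C(=O)C1=O | starting material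
7 | rac-4-hydroxy-2,3-dimethoxycyclobut-2-en-1-one | COC1=C(OC)C(=O)C1O | intermediate
8 | 3-methoxycyclobut-3-ene-1,2-dione (methyl semisquarate) | COC1=CC(=O)C1=O | intermediate
9 | rac-4-hydroxy-3-methoxycyclobut-2-en-1-one | COC1=CC(=O)C1O | intermediate
10 | rac-4-chloro-3-methoxycyclobut-2-en-1-one | COC1=CC(=O)C1Cl | intermediate
11 | carbon monoxide | [C-]#[O+] | starting material
12 | rac-4-[2,4-bis(benzyloxy)-6-methylbenzoyl]-3-methoxycyclobut-2-en-1-one | COC1=CC(=O)C1C(=O)c1c(C)cc(OCc2ccccc2)cc1OCc1ccccc1 | intermediate
13 | (3E)-5-[2,4-bis(benzyloxy)-6-methylphenyl]-3-methoxypenta-1,3-diene-1,5-dione (ketenyl and aroyl groups cis) | O=C=C/C(OC)=C\C(=O)c1c(C)cc(OCc2ccccc2)cc1OCc1ccccc1 | intermediate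
14 | 6-[2,4-bis(benzyloxy)-6-methylphenyl]-4-methoxy-2H-pyran-2-one | COc1cc(-c2c(OCc3ccccc3)cc(OCc3ccccc3)cc2C)oc(=O)c1 | intermediate
15 | N-{[4,6-bis(benzyloxy)-3-(4-methoxy-2-oxo-2H-pyran-6-yl)-2-methylphenyl]methylidene}-N-methylmethanaminium chloride | COc1cc(-c2c(OCc3ccccc3)cc(OCc3ccccc3)c(C=[N+](C)C)c2C)oc(=O)c1.[Cl-] | intermediate
16 | 4,6-bis(benzyloxy)-3-(4-methoxy-2-oxo-2H-pyran-6-yl)-2-methylbenzaldehyde | COc1cc(-c2c(OCc3ccccc3)cc(OCc3ccccc3)c(C=O)c2C)oc(=O)c1 | intermediate
17 | 4-(benzyloxy)-6-hydroxy-3-(4-methoxy-2-oxo-2H-pyran-6-yl)-2-methylbenzaldehyde | COc1cc(-c2c(OCc3ccccc3)cc(O)c(C=O)c2C)oc(=O)c1 | intermediate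
18 | (triphenylphosphoranylidene)ketene | O=C=C=P(c1ccccc1)(c1ccccc1)c1ccccc1 | starting material
19 | 5-(benzyloxy)-2-formyl-4-(4-methoxy-2-oxo-2H-pyran-6-yl)-3-methylphenyl (triphenyl-λ5-phosphanylidene)acetate | COc1cc(-c2c(OCc3ccccc3)cc(OC(=O)C=P(c3ccccc3)(c3ccccc3)c3ccccc3)c(C=O)c2C)oc(=O)c1 | intermediate
20 | 7-(benzyloxy)-6-(4-methoxy-2-oxo-2H-pyran-6-yl)-5-methyl-2H-chromen-2-one | COc1cc(-c2c(OCc3ccccc3)cc3oc(=O)ccc3c2C)oc(=O)c1 | intermediate
21 | [4-(benzyloxy)phenyl]boronic acid | OB(O)c1ccc(OCc2ccccc2)cc1 | starting material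
22 | (4R)-7-(benzyloxy)-4-[4-(benzyloxy)phenyl]-6-(4-methoxy-2-oxo-2H-pyran-6-yl)-5-methyl-3,4-dihydro-2H-chromen-2-one | COc1cc(-c2c(OCc3ccccc3)cc3c(c2C)[C@@H](c2ccc(OCc4ccccc4)cc2)CC(=O)O3)oc(=O)c1 | intermediate
23 | (4R)-7-hydroxy-4-(4-hydroxyphenyl)-6-(4-methoxy-2-oxo-2H-pyran-6-yl)-5-methyl-3,4-dihydro-2H-chromen-2-one | COc1cc(-c2c(O)cc3c(c2C)[C@@H](c2ccc(O)cc2)CC(=O)O3)oc(=O)c1 | target

## Step count and risks

Total step count: 12. Longest linear sequence: 9 steps (steps 1–3 then 7–12; the branch through steps 4–6 then 7–12 is equally long).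

**Step 7.**
- *Risk:* Transfer of the di-ortho-substituted aryl group from tin to acylpalladium may be slower than thermal ring opening and oligomerisation of the chlorocyclobutenone, or slower than protodestannylation. Coupling without CO uptake may also intrude.
- *Fallback:* It sets out from 2 and comes back at 14, and builds the pyranone by polar chemistry.
  - Vilsmeier–Haack formylation of 2 (POCl3, DMF) gives 2,4-bis(benzyloxy)-6-methylbenzaldehyde F1.
  - The lithium dienolate of methyl (E)-3-methoxybut-2-enoate (LDA, THF, −78 °C) adds through its γ-carbon. The adduct lactonises in the same operation to rac-6-[2,4-bis(benzyloxy)-6-methylphenyl]-4-methoxy-5,6-dihydro-2H-pyran-2-one F2.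
  - DDQ dehydrogenation in hot dioxane across the benzylic C6'–H and C5'–H gives 14.

**Step 11.**
- *Risk:* Insertion into the donor-substituted, peri-methylated coumarin may be so slow that protodeboronation consumes the boronic acid. Facial discrimination may also erode at the higher temperatures then needed.
- *Fallback:* It sets out from 14 and comes back at 23, and builds C4 on an open chain.
  - NBS (1 equiv, MeCN, low temperature) gives 6-[4,6-bis(benzyloxy)-3-bromo-2-methylphenyl]-4-methoxy-2H-pyran-2-one F3.
  - Palladium-catalysed borylation with tetrahydroxydiboron (XPhos–Pd precatalyst, KOAc, EtOH) gives [4,6-bis(benzyloxy)-3-(4-methoxy-2-oxo-2H-pyran-6-yl)-2-methylphenyl]boronic acid F4.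
  - 4-(Benzyloxy)aniline is diazotised (NaNO2, HBF4) to 4-(benzyloxy)benzenediazonium tetrafluoroborate F5.
  - Pd(0) with a chiral phosphate as anion phase-transfer catalyst (enantiomer chosen for 3R; Na2CO3, ether solvent) joins F5, benzyl acrylate and F4 in an enantioselective 1,1-diarylation. The sequence is Heck insertion, chain walk to the π-benzyl, transmetalation and reductive elimination. The product is benzyl (3R)-3-[4,6-bis(benzyloxy)-3-(4-methoxy-2-oxo-2H-pyran-6-yl)-2-methylphenyl]-3-[4-(benzyloxy)phenyl]propanoate F6.
  - Hydrogenolysis of the four benzyl groups gives (3R)-3-[4,6-dihydroxy-3-(4-methoxy-2-oxo-2H-pyran-6-yl)-2-methylphenyl]-3-(4-hydroxyphenyl)propanoic acid F7. This lactonises through the hydroxyl ortho to the side chain (cat. TsOH if needed) to 23.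
  - This line is second choice because boron sits between OBn and CH3.

**Step 6.**
- *Risk:* Displacement at the strained α-keto carbon may be slow. Phosphine may quaternise with the product chloride. The small chloride may be lost through volatility or ring opening on isolation.
- *Fallback:* It sets out from 9 and comes back at 14, and does without the chloride.
  - Methyl chloroformate and pyridine convert 9 into methyl (2-methoxy-4-oxocyclobut-2-en-1-yl) carbonate F8.
  - F8 is used as the allylic electrophile in the palladium coupling with 5 and 11. Ionisation with loss of CO2 gives the same mirror-symmetric η3-oxocyclobutenyl palladium species, the liberated methoxide takes up the tin, and the cascade proceeds to 14.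

## Further compounds

F1 | step 7 | 2,4-bis(benzyloxy)-6-methylbenzaldehyde | Cc1cc(OCc2ccccc2)cc(OCc2ccccc2)c1C=O
F2 | step 7 | rac-6-[2,4-bis(benzyloxy)-6-methylphenyl]-4-methoxy-5,6-dihydro-2H-pyran-2-one | COC1=CC(=O)OC(C1)c1c(C)cc(OCc2ccccc2)cc1OCc1ccccc1
F3 | step 11 | 6-[4,6-bis(benzyloxy)-3-bromo-2-methylphenyl]-4-methoxy-2H-pyran-2-one | COc1cc(-c2c(OCc3ccccc3)cc(OCc3ccccc3)c(Br)c2C)oc(=O)c1
F4 | step 11 | [4,6-bis(benzyloxy)-3-(4-methoxy-2-oxo-2H-pyran-6-yl)-2-methylphenyl]boronic acid | COc1cc(-c2c(OCc3ccccc3)cc(OCc3ccccc3)c(B(O)O)c2C)oc(=O)c1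
F5 | step 11 | 4-(benzyloxy)benzenediazonium tetrafluoroborate | N#[N+]c1ccc(OCc2ccccc2)cc1.F[B-](F)(F)F
F6 | step 11 | benzyl (3R)-3-[4,6-bis(benzyloxy)-3-(4-methoxy-2-oxo-2H-pyran-6-yl)-2-methylphenyl]-3-[4-(benzyloxy)phenyl]propanoate | COc1cc(-c2c(OCc3ccccc3)cc(OCc3ccccc3)c(c2C)[C@@H](c2ccc(OCc3ccccc3)cc2)CC(=O)OCc2ccccc2)oc(=O)c1
F7 | step 11 | (3R)-3-[4,6-dihydroxy-3-(4-methoxy-2-oxo-2H-pyran-6-yl)-2-methylphenyl]-3-(4-hydroxyphenyl)propanoic acid | COc1cc(-c2c(O)cc(O)c(c2C)[C@@H](c2ccc(O)cc2)CC(=O)O)oc(=O)c1
F8 | step 6 | rac-methyl (2-methoxy-4-oxocyclobut-2-en-1-yl) carbonate | COC(=O)OC1C(=O)C=C1OC
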